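The dihydrofuran ring O1–C2–C3–C3a–C7a is cut at both bonds to C2: O1–C2 and C2–C3. The o-hydroxybenzyl unit C7a(O1)–C3a–C3, which carries the meta-dioxygenated aryl that no Friedel–Crafts reaction can deliver, is used as an o-quinone methide (a transiently dearomatised benzo ring). C2 with its catechol aryl arrives as a one-carbon benzylidene from a limonene-derived chiral sulfonium ylide. One formal [4+1] annulation forms both bonds, closes the ring and sets C2 and C3 (trans, 2S,3S), while funnelling the racemic sulfone precursor through the planar quinone methide. Precursors: a racemic 2-[aryl(tosyl)methyl]-4-bromophenol and an enantiopure benzylsulfonium salt; the bromide later carries the stilbene.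

Key step: step 5

Assumption: the (1R,4R,5R)-sulfide 9 ((R)-limonene series) is taken to deliver the 2S sense by the usual model for its benzyl ylide (S-benzyl exo, aryl syn to the sulfur lone pair, attack remote from the CMe2 bridge); the antipodal sulfide is equally available and would be used in the same way if the opposite sense were found.

Step 1
Reactants: 1 3,5-bis(benzyloxy)benzaldehyde
Product: 2 3,5-bis(benzyloxy)styrene
Conditions: Ph3PCH3Br, KOtBu, THF, 0 °C → rt
Reagents that add atoms: methyltriphenylphosphonium bromide, C[P+](c1ccccc1)(c1ccccc1)c1ccccc1.[Br-]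
Why: Wittig methylenation of a non-enolisable aryl aldehyde with the unstabilised ylide is reliable, and the benzyl ethers are inert to the base.

Step 2
Reactants: 3 1-bromo-3,5-bis(benzyloxy)benzene; 4 5-bromo-2-hydroxybenzaldehyde
Product: 6 4-bromo-2-{[3,5-bis(benzyloxy)phenyl](hydroxy)methyl}phenol (racemic), via aryl Grignard reagent 5 (not isolated)
Conditions: 3 (2.3 equiv), Mg, LiCl, THF, 40 °C; then 4, THF, 0 °C → rt; aq NH4Cl
Reagents that add atoms: none
Why: Grignard 1,2-addition to the aldehyde, in which the first equivalent only deprotonates the phenol and the aryl C–Br bond of 4 does not exchange with an aryl Grignard at 0 °C; the new carbinol centre is racemic and is erased in step 5.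

Step 3
Reactants: 6 4-bromo-2-{[3,5-bis(benzyloxy)phenyl](hydroxy)methyl}phenol
Product: 7 4-bromo-2-{[3,5-bis(benzyloxy)phenyl](4-methylbenzenesulfonyl)methyl}phenol (racemic)
Conditions: p-TolSO2Na (2 equiv), HCO2H, CH2Cl2, rt
Reagents that add atoms: sodium p-toluenesulfinate, Cc1ccc(cc1)S(=O)[O-].[Na+]
Why: acid-promoted SN1-type substitution, in which the o-hydroxybenzhydrol ionises to the o-quinone methide or benzylic cation and is trapped at sulfur by the sulfinate, should give the bench-stable sulfone as a racemate.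

Step 4
Reactants: 8 3,4-bis(benzyloxy)benzyl alcohol; 9 (1R,4R,5R)-isothiocineole
Product: 10 (1R,4R,5R,6R)-6-[3,4-bis(benzyloxy)benzyl]-4,7,7-trimethyl-6-thiabicyclo[3.2.1]octan-6-ium tetrafluoroborate
Conditions: HBF4·OEt2 (1.0 equiv), 9 (1.1 equiv), CH2Cl2, −20 °C → rt; precipitation with Et2O
Reagents that add atoms: tetrafluoroboric acid (as its diethyl etherate), [H+].F[B-](F)(F)F
Why: S-alkylation of the sulfide by the p-alkoxybenzyl cation released from the alcohol (SN1) should occur on the exo lone pair of the bicycle, syn to the one-carbon bridge, to give one diastereomer at sulfur, and the non-nucleophilic counter-ion prevents reversal.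

Step 5
Reactants: 7 4-bromo-2-{[3,5-bis(benzyloxy)phenyl](4-methylbenzenesulfonyl)methyl}phenol; 10 sulfonium tetrafluoroborate
Product: 14 (2S,3S)-2-[3,4-bis(benzyloxy)phenyl]-3-[3,5-bis(benzyloxy)phenyl]-5-bromo-2,3-dihydro-1-benzofuran, via o-quinone methide 11 (not isolated), via sulfonium ylide 12 (not isolated), via betaine 13 (not isolated)
Conditions: 10 (1.5 equiv), Cs2CO3 (3 equiv), MeCN–CH2Cl2 (1:1), −20 °C → rt, slow addition of 7
Reagents that add atoms: none
Why: Cs2CO3 turns racemic 7 into the planar E-o-quinone methide 11 by 1,4-elimination of sulfinate and 10 into ylide 12; the ylide carbon adds 1,4 to the exocyclic methide carbon (C2–C3 bond, the benzo ring re-aromatises) to give phenoxide–sulfonium betaine 13, whose phenoxide displaces the sulfide in a 5-exo-tet SN2 closure (O1–C2 bond, inversion at C2) that releases 9. The closest known reaction type is the formal [4+1] annulation of sulfonium ylides with o-quinone methides generated from 2-(sulfonylalkyl)phenols, which gives trans-2,3-dihydrobenzofurans, combined with benzylidene transfer from isothiocineole-derived sulfonium salts as known from epoxidation, aziridination and cyclopropanation. C2 is controlled by the sulfide: the ylide should react as one conformer (aryl syn to the sulfur lone pair, away from C7) on the face remote from the CMe2 bridge, and the stereospecific inversion should then give 2S. C3 is controlled by the relative topicity of the addition: the two aryl groups stay anti in the addition transition state, and only the betaine that reaches the O−/S+ antiperiplanar geometry without eclipsing them closes readily, which should give the 2,3-trans ring and hence 3S. The step needs C-attack of the ylide to outrun O-benzylation of the phenoxide by 10 and oligomerisation of 11; both should be held back because 11 is released slowly into an excess of the soft carbon nucleophile. Because both enantiomers of 7 pass through the same achiral 11, the step is stereoconvergent; a minor cis isomer would be (2S,3R) and is removed by chromatography, not epimerised.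

Step 6
Reactants: 14 (2S,3S)-5-bromo-2,3-diaryl-2,3-dihydrobenzofuran; 2 3,5-bis(benzyloxy)styrene
Product: 15 (2S,3S)-2-[3,4-bis(benzyloxy)phenyl]-3-[3,5-bis(benzyloxy)phenyl]-5-[(E)-3,5-bis(benzyloxy)styryl]-2,3-dihydro-1-benzofuran
Conditions: Pd(OAc)2 (5 mol %), P(o-tol)3 (10 mol %), Et3N (3 equiv), DMF, 100 °C
Reagents that add atoms: none
Why: Mizoroki–Heck coupling (oxidative addition, syn-carbopalladation at the terminal styrene carbon, syn-β-hydride elimination) should give the E-stilbene, and the C2 and C3 hydrogens are not acidic enough for the amine base to touch the stereocentres.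

Step 7
Reactants: 15 hexabenzyl ether
Product: 16 5-[(E)-2-[(2S,3S)-2-(3,4-dihydroxyphenyl)-3-(3,5-dihydroxyphenyl)-2,3-dihydro-1-benzofuran-5-yl]ethenyl]benzene-1,3-diol (CNP0207985.1)
Conditions: BCl3 (1 M in CH2Cl2, 15 equiv), C6Me5H (18 equiv), CH2Cl2, −78 °C; then MeOH–H2O, −78 °C → rt, under argon
Reagents that add atoms: none
Why: Lewis-acid cleavage of aryl benzyl ethers with pentamethylbenzene as a non-basic benzyl-cation scavenger at −78 °C should spare the stilbene (no hydrogenation), and any ionisation of the C2–O bond would reclose to the thermodynamic trans ring with C3 untouched.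

Compound list
1 | 3,5-bis(benzyloxy)benzaldehyde | O=Cc1cc(OCc2ccccc2)cc(OCc2ccccc2)c1 | starting material
2 | 3,5-bis(benzyloxy)styrene | C=Cc1cc(OCc2ccccc2)cc(OCc2ccccc2)c1 | intermediate
3 | 1-bromo-3,5-bis(benzyloxy)benzene | Brc1cc(OCc2ccccc2)cc(OCc2ccccc2)c1 | starting material
4 | 5-bromo-2-hydroxybenzaldehyde | O=Cc1cc(Br)ccc1O | starting material
5 | 3,5-bis(benzyloxy)phenylmagnesium bromide | Br[Mg]c1cc(OCc2ccccc2)cc(OCc2ccccc2)c1 | intermediate (not isolated)
6 | 4-bromo-2-{[3,5-bis(benzyloxy)phenyl](hydroxy)methyl}phenol, racemic | OC(c1cc(OCc2ccccc2)cc(OCc2ccccc2)c1)c1cc(Br)ccc1O | intermediate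
7 | 4-bromo-2-{[3,5-bis(benzyloxy)phenyl](4-methylbenzenesulfonyl)methyl}phenol, racemic | Cc1ccc(cc1)S(=O)(=O)C(c1cc(OCc2ccccc2)cc(OCc2ccccc2)c1)c1cc(Br)ccc1O | intermediate
8 | 3,4-bis(benzyloxy)benzyl alcohol | OCc1ccc(OCc2ccccc2)c(OCc2ccccc2)c1 | starting material
9 | (1R,4R,5R)-isothiocineole, (1R,4R,5R)-4,7,7-trimethyl-6-thiabicyclo[3.2.1]octane | C[C@@H]1CC[C@@H]2C[C@H]1SC2(C)C | starting material
10 | (1R,4R,5R,6R)-6-[3,4-bis(benzyloxy)benzyl]-4,7,7-trimethyl-6-thiabicyclo[3.2.1]octan-6-ium tetrafluoroborate | C[C@@H]1CC[C@@H]2C[C@H]1[S@@+](Cc3ccc(OCc4ccccc4)c(OCc5ccccc5)c3)C2(C)C.F[B-](F)(F)F | intermediate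
11 | (6E)-4-bromo-6-[3,5-bis(benzyloxy)benzylidene]cyclohexa-2,4-dien-1-one (o-quinone methide) | O=C1C=CC(Br)=C/C1=C\c2cc(OCc3ccccc3)cc(OCc4ccccc4)c2 | intermediate (not isolated)
12 | sulfonium ylide of 10 (benzylic carbanion on sulfur) | C[C@@H]1CC[C@@H]2C[C@H]1[S@@+]([CH-]c3ccc(OCc4ccccc4)c(OCc5ccccc5)c3)C2(C)C | intermediate (not isolated)
13 | betaine: phenoxide with the sulfonium group on the future C2 and the new C2–C3 bond | C[C@@H]1CC[C@@H]2C[C@H]1[S@@+]([C@@H](c3ccc(OCc4ccccc4)c(OCc5ccccc5)c3)[C@@H](c3cc(OCc4ccccc4)cc(OCc5ccccc5)c3)c3cc(Br)ccc3[O-])C2(C)C | intermediate (not isolated)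
14 | (2S,3S)-2-[3,4-bis(benzyloxy)phenyl]-3-[3,5-bis(benzyloxy)phenyl]-5-bromo-2,3-dihydro-1-benzofuran | Brc1ccc2c(c1)[C@H](c1cc(OCc3ccccc3)cc(OCc3ccccc3)c1)[C@@H](c1ccc(OCc3ccccc3)c(OCc3ccccc3)c1)O2 | intermediate
15 | (2S,3S)-2-[3,4-bis(benzyloxy)phenyl]-3-[3,5-bis(benzyloxy)phenyl]-5-[(E)-3,5-bis(benzyloxy)styryl]-2,3-dihydro-1-benzofuran | O(Cc1ccccc1)c1cc(OCc2ccccc2)cc(/C=C/c2ccc3c(c2)[C@H](c2cc(OCc4ccccc4)cc(OCc4ccccc4)c2)[C@@H](c2ccc(OCc4ccccc4)c(OCc4ccccc4)c2)O3)c1 | intermediate
16 | 5-[(E)-2-[(2S,3S)-2-(3,4-dihydroxyphenyl)-3-(3,5-dihydroxyphenyl)-2,3-dihydro-1-benzofuran-5-yl]ethenyl]benzene-1,3-diol | Oc1cc(O)cc(/C=C/c2ccc3c(c2)[C@H](c2cc(O)cc(O)c2)[C@@H](c2ccc(O)c(O)c2)O3)c1 | target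

Total step count: 7. Longest linear sequence: 5 steps (steps 2, 3, 5, 6, 7).

Steps most likely to fail

1. Step 5. The ylide may discriminate poorly between its two faces, the 1,4-addition may lose its trans preference, or the phenoxide may be O-benzylated by the sulfonium salt faster than the annulation proceeds. The fallback sets out from 6 and builds the ring by a C–H insertion instead:
   - The phenol of 6 is alkylated with commercial 3,4-bis(benzyloxy)benzyl chloride (K2CO3, DMF) to the aryl benzyl ether carbinol F1.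
   - MnO2 oxidation gives the diaryl ketone F2, and hydrazine hydrate (AcOH cat., EtOH, reflux) gives the hydrazone F3.
   - MnO2 oxidation of F3 gives the diaryl diazomethane F4, which is filtered and treated at 0 °C with a chiral dirhodium tetrakis[N-phthaloyl(adamantyl)glycinate] catalyst, its enantiomer chosen to set 3S.
   - The donor/donor carbene should insert into the benzylic ether C–H bond to give the cis-(2R,3S)-dihydrobenzofuran F5.
   - Brief treatment of F5 with CF3CO2H in CH2Cl2 at 0 °C should epimerise C2 alone, through the p-benzyloxy-stabilised benzylic cation, to the trans isomer. The route is rejoined at 14.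

2. Step 7. Six ethers may not all be cleaved in one pot, and the liberated electron-rich stilbene may undergo hydrochlorination, Friedel–Crafts benzylation or oligomerisation under the Lewis acid. The fallback sets out from 14, moves the Lewis-acid step ahead of the alkene and ends with a fluoride desilylation:
   - BCl3/C6Me5H at −78 °C on 14 gives the tetraphenol bromide F6, which is silylated (TBSCl, imidazole, DMF) to the tetrakis(silyl ether) F7.
   - Commercial 3,5-dihydroxybenzaldehyde is silylated to 3,5-bis(tert-butyldimethylsilyloxy)benzaldehyde F8 and methylenated (Ph3PCH3Br, KOtBu) to 3,5-bis(tert-butyldimethylsilyloxy)styrene F9.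
   - Mizoroki–Heck coupling of F7 with F9 (Pd(OAc)2, P(o-tol)3, Et3N, DMF, 90 °C) gives the hexakis(silyl ether) F10.
   - Bu4NF buffered with AcOH in THF at 0 °C under argon should release the hexaphenol. The route is rejoined at 16.

3. Step 6. Oxidative addition into the electron-rich aryl bromide may be slow, so that styrene oligomerisation, 1,1-arylation or E/Z mixtures take over. The fallback sets out from 14 and forms the alkene by olefination instead:
   - Bromine–lithium exchange (n-BuLi, THF, −78 °C) gives the aryllithium F11, which is formylated with DMF to the 5-carbaldehyde F12.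
   - Commercial 3,5-bis(benzyloxy)benzyl bromide and P(OEt)3 (Michaelis–Arbuzov, 130 °C) give diethyl [3,5-bis(benzyloxy)benzyl]phosphonate F13.
   - Horner–Wadsworth–Emmons reaction of F13 (NaH, THF, 0 °C) with F12 should give the E-stilbene. The route is rejoined at 15.

Further compounds
F1 | step 5 | {2-[3,4-bis(benzyloxy)benzyloxy]-5-bromophenyl}[3,5-bis(benzyloxy)phenyl]methanol, racemic | OC(c1cc(OCc2ccccc2)cc(OCc2ccccc2)c1)c1cc(Br)ccc1OCc1ccc(OCc2ccccc2)c(OCc2ccccc2)c1
F2 | step 5 | {2-[3,4-bis(benzyloxy)benzyloxy]-5-bromophenyl}[3,5-bis(benzyloxy)phenyl]methanone | O=C(c1cc(OCc2ccccc2)cc(OCc2ccccc2)c1)c1cc(Br)ccc1OCc1ccc(OCc2ccccc2)c(OCc2ccccc2)c1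
F3 | step 5 | hydrazone of ketone F2 (E/Z mixture) | NN=C(c1cc(OCc2ccccc2)cc(OCc2ccccc2)c1)c1cc(Br)ccc1OCc1ccc(OCc2ccccc2)c(OCc2ccccc2)c1
F4 | step 5 | diaryl diazomethane from F3 | [N-]=[N+]=C(c1cc(OCc2ccccc2)cc(OCc2ccccc2)c1)c1cc(Br)ccc1OCc1ccc(OCc2ccccc2)c(OCc2ccccc2)c1
F5 | step 5 | (2R,3S)-2-[3,4-bis(benzyloxy)phenyl]-3-[3,5-bis(benzyloxy)phenyl]-5-bromo-2,3-dihydro-1-benzofuran (cis) | Brc1ccc2c(c1)[C@H](c1cc(OCc3ccccc3)cc(OCc3ccccc3)c1)[C@H](c1ccc(OCc3ccccc3)c(OCc3ccccc3)c1)O2
F6 | step 7 | (2S,3S)-5-bromo-2-(3,4-dihydroxyphenyl)-3-(3,5-dihydroxyphenyl)-2,3-dihydro-1-benzofuran | Brc1ccc2c(c1)[C@H](c1cc(O)cc(O)c1)[C@@H](c1ccc(O)c(O)c1)O2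
F7 | step 7 | tetrakis(tert-butyldimethylsilyl) ether of F6 | Brc1ccc2c(c1)[C@H](c1cc(O[Si](C)(C)C(C)(C)C)cc(O[Si](C)(C)C(C)(C)C)c1)[C@@H](c1ccc(O[Si](C)(C)C(C)(C)C)c(O[Si](C)(C)C(C)(C)C)c1)O2
F8 | step 7 | 3,5-bis(tert-butyldimethylsilyloxy)benzaldehyde | O=Cc1cc(O[Si](C)(C)C(C)(C)C)cc(O[Si](C)(C)C(C)(C)C)c1
F9 | step 7 | 3,5-bis(tert-butyldimethylsilyloxy)styrene | C=Cc1cc(O[Si](C)(C)C(C)(C)C)cc(O[Si](C)(C)C(C)(C)C)c1
F10 | step 7 | hexakis(tert-butyldimethylsilyl) ether of 16 | CC(C)(C)[Si](C)(C)Oc1cc(O[Si](C)(C)C(C)(C)C)cc(/C=C/c2ccc3c(c2)[C@H](c2cc(O[Si](C)(C)C(C)(C)C)cc(O[Si](C)(C)C(C)(C)C)c2)[C@@H](c2ccc(O[Si](C)(C)C(C)(C)C)c(O[Si](C)(C)C(C)(C)C)c2)O3)c1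
F11 | step 6 | 5-lithio derivative of 14 | [Li]c1ccc2c(c1)[C@H](c1cc(OCc3ccccc3)cc(OCc3ccccc3)c1)[C@@H](c1ccc(OCc3ccccc3)c(OCc3ccccc3)c1)O2
F12 | step 6 | (2S,3S)-2-[3,4-bis(benzyloxy)phenyl]-3-[3,5-bis(benzyloxy)phenyl]-2,3-dihydro-1-benzofuran-5-carbaldehyde | O=Cc1ccc2c(c1)[C@H](c1cc(OCc3ccccc3)cc(OCc3ccccc3)c1)[C@@H](c1ccc(OCc3ccccc3)c(OCc3ccccc3)c1)O2
F13 | step 6 | diethyl [3,5-bis(benzyloxy)benzyl]phosphonate | CCOP(=O)(OCC)Cc1cc(OCc2ccccc2)cc(OCc2ccccc2)c1
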